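## Retrosynthetic overview

1. The target comes from its bis-TBS ether by one final desilylation; both primary hydroxyls stay silylated throughout.
2. The ten-membered carbocycle and the γ-lactone are made in one flask from a fully functionalised open-chain (farnesane-type) bromo-dienal. CrCl2 joins C7 (allyl terminus) to C6 (aldehyde), the bond that germacrene synthase makes from farnesyl diphosphate, and the 6-alkoxide then closes onto the C12 ester. The 8-ester, the oxirane and the Z,E-diene are already in place.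
3. The open chain comes from a C3–C4 Sonogashira union of a Z-iodoalkene (C4–C6, C15) with an epoxy-alkyne (C1–C2, C7–C14), followed by cis-semihydrogenation.
4. The epoxy-alkyne comes from an (R)-glycidyl ether (C7–C9): acetylide opening, Negishi carboalumination (E-Δ1(10) olefin), Sharpless epoxidation of that olefin, alkyne homologation, acylation with O-TBS sarracinic acid, acrylate installation.
5. Ring order: oxirane (on the open chain) → carbocycle (C6–C7) → lactone (O6–C12), the last two in the same operation.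

Assumption: the SMILES is read as the (1R,6R,7R,8R,10R) isomer in germacrane numbering (1β,10α-epoxide, 6α-O lactone, 8β-ester, cis C2=C3, ring-cis C4=C5); germacrane locants are used in names and comments below, and (R)-4-methoxybenzyl glycidyl ether is taken as a catalogue compound.

## Route

Step 1
Reactants: 1 (E)-but-2-enal (crotonaldehyde)
Product: 2 (Z)-2-iodobut-2-enal
Conditions: I2, K2CO3, DMAP (cat.), THF/H2O (1:1), rt
Reagents that add atoms: iodine, [I][I]
Why: α-Iodination of an enal by conjugate addition of DMAP, iodination of the enolate and E1cB loss of DMAP gives the Z-iodoenal, in which the formyl group stays trans to the methyl group.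

Step 2
Reactants: 2 (Z)-2-iodobut-2-enal
Product: 3 (Z)-2-iodobut-2-en-1-ol
Conditions: NaBH4, CeCl3·7H2O, MeOH, 0 °C
Reagents that add atoms: none
Why: Luche 1,2-reduction of the enal leaves the alkenyl iodide and its geometry untouched.

Step 3
Reactants: 3 (Z)-2-iodobut-2-en-1-ol
Product: 4 (Z)-tert-butyl[(2-iodobut-2-en-1-yl)oxy]dimethylsilane
Conditions: TBSCl, imidazole, DMF, 0 °C → rt
Reagents that add atoms: tert-butyldimethylsilyl chloride, CC(C)(C)[Si](C)(C)Cl
Why: Standard silylation of a primary allylic alcohol.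

Step 4
Reactants: 4 (Z)-tert-butyl[(2-iodobut-2-en-1-yl)oxy]dimethylsilane
Product: 6 (Z)-2-{[(tert-butyldimethylsilyl)oxy]methyl}but-2-enoic acid (O-TBS sarracinic acid), via alkenyllithium 5 (not isolated)
Conditions: t-BuLi (2.1 equiv), Et2O, −78 °C; CO2 (gas), −78 → 0 °C; 1 M HCl to pH 3
Reagents that add atoms: carbon dioxide, O=C=O
Why: Iodine–lithium exchange and carboxylation both proceed with retention at the alkenyl carbon, so the carboxyl group ends up cis to the methyl group (sarracinate geometry).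

Step 5
Reactants: 7 but-2-yne-1,4-diol
Product: 8 4-[(tert-butyldimethylsilyl)oxy]but-2-yn-1-ol
Conditions: TBSCl (1 equiv), imidazole, 7 (4 equiv), DMF, 0 °C
Reagents that add atoms: tert-butyldimethylsilyl chloride, CC(C)(C)[Si](C)(C)Cl
Why: Statistical monosilylation of a cheap symmetric diol used in excess.

Step 6
Reactants: 8 4-[(tert-butyldimethylsilyl)oxy]but-2-yn-1-ol
Product: 10 (Z)-4-[(tert-butyldimethylsilyl)oxy]-3-iodobut-2-en-1-ol, via cyclic alkenylaluminate 9 (not isolated)
Conditions: NaAlH2(OCH2CH2OMe)2, THF, 0 °C → rt; then I2, THF, −78 → 0 °C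
Reagents that add atoms: iodine, [I][I]
Why: Hydroxyl-directed trans-hydroalumination of the propargylic alcohol places aluminium on C4 cis to the CH2OH carbon (five-membered alkoxyaluminate), and iodinolysis with retention gives the iodide that carries the ring-cis C4=C5 geometry.

Step 7
Reactants: 11 (R)-2-{[(4-methoxybenzyl)oxy]methyl}oxirane
Product: 12 (R)-1-[(4-methoxybenzyl)oxy]pent-4-yn-2-ol
Conditions: LiC≡CH·H2NCH2CH2NH2, DMSO, 0 °C → rt
Reagents that add atoms: lithium acetylide ethylenediamine complex, [Li+].[C-]#C.NCCN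
Why: SN2 opening of the terminal epoxide carbon by acetylide leaves the stereocentre (future C8, R) untouched.

Step 8
Reactants: 12 (R)-1-[(4-methoxybenzyl)oxy]pent-4-yn-2-ol
Product: 15 (2E,5R)-6-[(4-methoxybenzyl)oxy]-3-methylhex-2-ene-1,5-diol, via alkenylalane 13 (not isolated), via lithium alanate 14 (not isolated)
Conditions: Me3Al (3.5 equiv), Cp2ZrCl2 (0.25 equiv), CH2Cl2, 0 °C → rt; then n-BuLi, THF, −78 °C; (CH2O)n, −78 °C → rt
Reagents that add atoms: trimethylaluminium, C[Al](C)C; paraformaldehyde (as formaldehyde), C=O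
Why: Zirconium-catalysed Negishi carboalumination adds CH3 and Al syn across the alkyne (CH3 to the internal carbon), and hydroxymethylation of the alanate with retention fixes the E-trisubstituted C1=C10 olefin.

Step 9
Reactants: 15 (2E,5R)-6-[(4-methoxybenzyl)oxy]-3-methylhex-2-ene-1,5-diol
Product: 16 (2R)-1-[(2R,3R)-3-(hydroxymethyl)-2-methyloxiran-2-yl]-3-[(4-methoxybenzyl)oxy]propan-2-ol
Conditions: Ti(OiPr)4 (10 mol%), D-(−)-diisopropyl tartrate (12 mol%), t-BuOOH, 4 Å molecular sieves, CH2Cl2, −20 °C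
Reagents that add atoms: tert-butyl hydroperoxide, CC(C)(C)OO
Why: Sharpless asymmetric epoxidation of the primary E-allylic alcohol sets C1 and C10 as (1R,10R) under reagent control by the D-tartrate, and the remote homoallylic C8–OH does not compete.

Step 10
Reactants: 16 (2R)-1-[(2R,3R)-3-(hydroxymethyl)-2-methyloxiran-2-yl]-3-[(4-methoxybenzyl)oxy]propan-2-ol
Product: 18 (2R)-1-[(2R,3R)-3-ethynyl-2-methyloxiran-2-yl]-3-[(4-methoxybenzyl)oxy]propan-2-ol, via epoxy aldehyde 17 (not isolated)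
Conditions: TEMPO (10 mol%), PhI(OAc)2, CH2Cl2, rt; then MeOH, K2CO3, dimethyl (1-diazo-2-oxopropyl)phosphonate, 0 °C → rt
Reagents that add atoms: dimethyl (1-diazo-2-oxopropyl)phosphonate, CC(=O)C(=[N+]=[N-])P(=O)(OC)OC
Why: TEMPO/PhI(OAc)2 oxidises the primary alcohol in the presence of the secondary one (the trans-oxirane prevents lactol formation), and Ohira–Bestmann homologation converts the epoxy aldehyde into the alkyne (C2≡C3) without touching the oxirane stereocentres.

Step 11
Reactants: 18 (2R)-1-[(2R,3R)-3-ethynyl-2-methyloxiran-2-yl]-3-[(4-methoxybenzyl)oxy]propan-2-ol; 6 (Z)-2-{[(tert-butyldimethylsilyl)oxy]methyl}but-2-enoic acid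
Product: 20 (2R)-1-[(2R,3R)-3-ethynyl-2-methyloxiran-2-yl]-3-[(4-methoxybenzyl)oxy]propan-2-yl (Z)-2-{[(tert-butyldimethylsilyl)oxy]methyl}but-2-enoate, via mixed anhydride 19 (not isolated)
Conditions: 6, 2,4,6-trichlorobenzoyl chloride, Et3N, toluene, rt; then 18, DMAP, rt
Reagents that add atoms: none
Why: Yamaguchi esterification acylates the hindered secondary C8–OH at room temperature with retention at C8 and without Z→E isomerisation of the α-branched enoate.

Step 12
Reactants: 20 PMB-protected ester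
Product: 21 (2R)-1-[(2R,3R)-3-ethynyl-2-methyloxiran-2-yl]-3-hydroxypropan-2-yl (Z)-2-{[(tert-butyldimethylsilyl)oxy]methyl}but-2-enoate
Conditions: DDQ, CH2Cl2/pH 7 buffer (10:1), 0 °C
Reagents that add atoms: none
Why: Oxidative cleavage of the 4-methoxybenzyl ether under buffered conditions spares the silyl ether, ester, alkyne and oxirane.

Step 13
Reactants: 21 primary alcohol (C7–OH)
Product: 22 (2R)-1-[(2R,3R)-3-ethynyl-2-methyloxiran-2-yl]-3-oxopropan-2-yl (Z)-2-{[(tert-butyldimethylsilyl)oxy]methyl}but-2-enoate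
Conditions: Dess–Martin periodinane, NaHCO3, CH2Cl2, 0 °C
Reagents that add atoms: none
Why: Buffered Dess–Martin oxidation gives the α-acyloxy aldehyde (C7) under neutral conditions, which avoids epimerisation at C8 and acyl migration.

Step 14
Reactants: 22 α-acyloxy aldehyde
Product: 23 methyl (4R)-5-[(2R,3R)-3-ethynyl-2-methyloxiran-2-yl]-3-hydroxy-2-methylidene-4-{[(Z)-2-{[(tert-butyldimethylsilyl)oxy]methyl}but-2-enoyl]oxy}pentanoate (both C7 epimers)
Conditions: iBu2AlH, N-methylmorpholine N-oxide, THF, 0 °C; methyl propiolate, 0 °C; then 22, 0 °C → rt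
Reagents that add atoms: methyl propiolate, C#CC(=O)OC
Why: Hydroalumination of the propiolate gives an α-aluminoacrylate that adds to the aldehyde (vinylalumination, a fast and non-basic route to Baylis–Hillman-type adducts), so C8 is not epimerised and the 8-ester does not shift; the new C7 carbinol is formed as a mixture, which is irrelevant because C7 becomes sp2 in step 18.

Step 15
Reactants: 23 hydroxy acrylate with terminal alkyne; 10 (Z)-4-[(tert-butyldimethylsilyl)oxy]-3-iodobut-2-en-1-ol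
Product: 24 C6–C7-seco enyne: methyl ester (C12) with 11(13)-methylidene, 7-OH, 8-O-(O-TBS sarracinoyl), (1R,10R)-oxirane, C2≡C3, ring-cis-type (4E) C4=C5, 15-OTBS, 6-OH
Conditions: Pd(PPh3)2Cl2 (5 mol%), CuI (10 mol%), Et3N, THF, rt
Reagents that add atoms: none
Why: Sonogashira coupling forms C3–C4 with retention of the iodoalkene geometry (C3 cis to C6), and oxidative addition of the alkenyl iodide to zerovalent palladium is far faster than ionisation of the propargylic oxirane at room temperature.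

Step 16
Reactants: 24 seco enyne
Product: 25 seco (2Z,4E)-diene diol (6-OH and 7-OH free)
Conditions: H2 (1 atm), Pd/CaCO3 poisoned with Pb(OAc)2 (Lindlar catalyst), quinoline, EtOAc, rt
Reagents that add atoms: none
Why: Lindlar semi-hydrogenation adds H2 syn to the alkyne to give the cis C2=C3 olefin, while the quinoline-poisoned catalyst is slow on the trisubstituted and conjugated alkenes and on the oxirane.

Step 17
Reactants: 25 seco (2Z,4E)-diene diol
Product: 26 seco (2Z,4E)-dienal (C6 aldehyde, 7-OH free)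
Conditions: MnO2 (activated, excess), CH2Cl2, 0 °C → rt
Reagents that add atoms: none
Why: MnO2 oxidises the electron-rich primary dienylic alcohol much faster than the electron-poor secondary allylic alcohol, and the neutral heterogeneous conditions preserve the Z,E-geometry.

Step 18
Reactants: 26 seco (2Z,4E)-dienal
Product: 30 bis-TBS ether of the target (15-OTBS; side-chain OTBS), via mesylate 27 (not isolated), via allylic bromide 28 (not isolated), via hydroxy ester 29 (not isolated)
Conditions: MsCl, Et3N, THF, −40 °C; LiBr, −40 → 0 °C; then addition by syringe pump (10 h) to CrCl2 (10 equiv), THF, rt, final 1 mM; aqueous NH4Cl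
Reagents that add atoms: none
Why: SN2′ displacement of the mesylate by bromide gives the Z-2-(bromomethyl)enoate, whose allylchromium (intramolecular Nozaki–Hiyama allylation, a reaction class already used to close germacranolide rings) attacks the tethered aldehyde through its γ-carbon C7 in a six-membered transition state; this forms C6–C7 and the exocyclic methylene, and the chromium 6-alkoxide lactonises onto the C12 methyl ester, with C6 and C7 set under macrocyclic control by the (8R) centre and the rigid Z,E-dienyl trans-oxirane and expected to give the natural trans-fused 6α-O/7α-H arrangement.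

Step 19
Reactants: 30 bis-TBS ether of the target
Product: 31 target, CNP0293319.2
Conditions: HF·pyridine, pyridine, THF, 0 °C → rt
Reagents that add atoms: none
Why: Buffered fluoride desilylation removes both primary allylic TBS ethers without opening the dienyl oxirane or adding to the methylene lactone.

## Compound list

1 | (E)-but-2-enal (crotonaldehyde) | C/C=C/C=O | starting material
2 | (Z)-2-iodobut-2-enal | C/C=C(\I)C=O | intermediate
3 | (Z)-2-iodobut-2-en-1-ol | C/C=C(\I)CO | intermediate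
4 | (Z)-tert-butyl[(2-iodobut-2-en-1-yl)oxy]dimethylsilane | C/C=C(\I)CO[Si](C)(C)C(C)(C)C | intermediate
5 | alkenyllithium from 4 (Li in place of I, geometry retained) | C/C=C(\[Li])CO[Si](C)(C)C(C)(C)C | intermediate
6 | (Z)-2-{[(tert-butyldimethylsilyl)oxy]methyl}but-2-enoic acid (O-TBS sarracinic acid) | C/C=C(\C(=O)O)CO[Si](C)(C)C(C)(C)C | intermediate
7 | but-2-yne-1,4-diol | OCC#CCO | starting material
8 | 4-[(tert-butyldimethylsilyl)oxy]but-2-yn-1-ol | OCC#CCO[Si](C)(C)C(C)(C)C | intermediate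
9 | sodium cyclic alkenyl(alkoxy)bis(2-methoxyethoxy)aluminate from 8 | [Na+].COCCO[Al-]1(OCCOC)OCC=C1CO[Si](C)(C)C(C)(C)C | intermediate
10 | (Z)-4-[(tert-butyldimethylsilyl)oxy]-3-iodobut-2-en-1-ol | OC/C=C(\I)CO[Si](C)(C)C(C)(C)C | intermediate
11 | (R)-2-{[(4-methoxybenzyl)oxy]methyl}oxirane | O1C[C@@H]1COCc1ccc(OC)cc1 | starting material
12 | (R)-1-[(4-methoxybenzyl)oxy]pent-4-yn-2-ol | C#CC[C@@H](O)COCc1ccc(OC)cc1 | intermediate
13 | (E)-alkenyldimethylalane from 12 (O-dimethylaluminium alkoxide) | C[Al](C)/C=C(\C)C[C@@H](O[Al](C)C)COCc1ccc(OC)cc1 | intermediate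
14 | lithium butyl(dimethyl)alkenylalanate from 13 | [Li+].CCCC[Al-](C)(C)/C=C(\C)C[C@@H](O[Al](C)C)COCc1ccc(OC)cc1 | intermediate
15 | (2E,5R)-6-[(4-methoxybenzyl)oxy]-3-methylhex-2-ene-1,5-diol | OC/C=C(\C)C[C@@H](O)COCc1ccc(OC)cc1 | intermediate
16 | (2R)-1-[(2R,3R)-3-(hydroxymethyl)-2-methyloxiran-2-yl]-3-[(4-methoxybenzyl)oxy]propan-2-ol | OC[C@H]1O[C@]1(C)C[C@@H](O)COCc1ccc(OC)cc1 | intermediate
17 | epoxy aldehyde from 16 (CHO in place of CH2OH, configuration unchanged) | O=C[C@H]1O[C@]1(C)C[C@@H](O)COCc1ccc(OC)cc1 | intermediate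
18 | (2R)-1-[(2R,3R)-3-ethynyl-2-methyloxiran-2-yl]-3-[(4-methoxybenzyl)oxy]propan-2-ol | C#C[C@H]1O[C@]1(C)C[C@@H](O)COCc1ccc(OC)cc1 | intermediate
19 | mixed anhydride of 6 with 2,4,6-trichlorobenzoic acid | C/C=C(\C(=O)OC(=O)c1c(Cl)cc(Cl)cc1Cl)CO[Si](C)(C)C(C)(C)C | intermediate
20 | O-TBS sarracinate ester of 18 (PMB ether at C7–O) | C#C[C@H]1O[C@]1(C)C[C@@H](OC(=O)/C(=C\C)CO[Si](C)(C)C(C)(C)C)COCc1ccc(OC)cc1 | intermediate
21 | primary alcohol from 20 (C7–OH) | C#C[C@H]1O[C@]1(C)C[C@@H](OC(=O)/C(=C\C)CO[Si](C)(C)C(C)(C)C)CO | intermediate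
22 | α-acyloxy aldehyde (C7 aldehyde, 8R) | C#C[C@H]1O[C@]1(C)C[C@@H](OC(=O)/C(=C\C)CO[Si](C)(C)C(C)(C)C)C=O | intermediate
23 | methyl 3-hydroxy-2-methylidene pentanoate adduct (C7 epimers; 8R; epoxy-alkyne) | C#C[C@H]1O[C@]1(C)C[C@@H](OC(=O)/C(=C\C)CO[Si](C)(C)C(C)(C)C)C(O)C(=C)C(=O)OC | intermediate
24 | C6–C7-seco enyne diol (C2≡C3, 4E, 6-OH, 7-OH, 15-OTBS) | OC/C=C(CO[Si](C)(C)C(C)(C)C)\C#C[C@H]1O[C@]1(C)C[C@@H](OC(=O)/C(=C\C)CO[Si](C)(C)C(C)(C)C)C(O)C(=C)C(=O)OC | intermediate
25 | C6–C7-seco (2Z,4E)-diene diol | OC/C=C(CO[Si](C)(C)C(C)(C)C)\C=C/[C@H]1O[C@]1(C)C[C@@H](OC(=O)/C(=C\C)CO[Si](C)(C)C(C)(C)C)C(O)C(=C)C(=O)OC | intermediate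
26 | C6–C7-seco (2Z,4E)-dienal (7-OH) | O=C/C=C(CO[Si](C)(C)C(C)(C)C)\C=C/[C@H]1O[C@]1(C)C[C@@H](OC(=O)/C(=C\C)CO[Si](C)(C)C(C)(C)C)C(O)C(=C)C(=O)OC | intermediate
27 | 7-O-mesylate of 26 | O=C/C=C(CO[Si](C)(C)C(C)(C)C)\C=C/[C@H]1O[C@]1(C)C[C@@H](OC(=O)/C(=C\C)CO[Si](C)(C)C(C)(C)C)C(OS(C)(=O)=O)C(=C)C(=O)OC | intermediate
28 | (Z)-2-(bromomethyl)enoate dienal (C13 bromide, C7=C11) | O=C/C=C(CO[Si](C)(C)C(C)(C)C)\C=C/[C@H]1O[C@]1(C)C[C@@H](OC(=O)/C(=C\C)CO[Si](C)(C)C(C)(C)C)/C=C(\CBr)C(=O)OC | intermediate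
29 | ten-membered 6-hydroxy 12-methyl ester (as its chromium alkoxide in the flask) | COC(=O)C(=C)[C@H]1[C@H](O)/C=C(CO[Si](C)(C)C(C)(C)C)\C=C/[C@H]2O[C@]2(C)C[C@H]1OC(=O)/C(=C\C)CO[Si](C)(C)C(C)(C)C | intermediate
30 | bis-TBS ether of the target | C=C1C(=O)O[C@@H]2/C=C(CO[Si](C)(C)C(C)(C)C)\C=C/[C@H]3O[C@]3(C)C[C@@H](OC(=O)/C(=C\C)CO[Si](C)(C)C(C)(C)C)[C@@H]12 | intermediate
31 | CNP0293319.2: 1β,10α-epoxy-15-hydroxy-8β-[(Z)-2-(hydroxymethyl)but-2-enoyloxy]germacra-2Z,4(ring-cis),11(13)-trien-12,6α-olide | C=C1C(=O)O[C@@H]2/C=C(CO)\C=C/[C@H]3O[C@]3(C)C[C@@H](OC(=O)/C(=C\C)CO)[C@@H]12 | target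

## Step count and risks

Total step count: 19 (4 for the side-chain acid, 2 for the iodoalkene, 13 in the main line; one-flask sequences counted as one step).
Longest linear sequence: 13 steps (steps 7–19, from compound 11).

The three steps most likely to fail:

Step 18 (ring closure). The allylchromium carries the 8-carboxylate in a 1,4-relationship and may eliminate it to a diene before the slow ten-membered closure, and the C6/C7 configuration rests on macrocyclic control alone. The fallback takes the ester out of the ring-closing substrate and acylates after ring closure. It sets out from compound 18: silylation (TESCl, imidazole) gives the triethylsilyl ether F1, DDQ gives the primary alcohol F2, and Dess–Martin oxidation gives the aldehyde F3. Vinylalumination as in step 14 gives the hydroxy acrylate F4, Sonogashira coupling with 10 gives the enyne F5, Lindlar reduction gives the diene F6, and MnO2 gives the dienal F7. The one-flask sequence of step 18 then runs through the mesylate F8, the allylic bromide F9 and the hydroxy ester F10 to the 8-O-TES lactone F11. HF·pyridine/pyridine at −10 °C removes only the secondary TES group to give the 8-hydroxy lactone F12, and Yamaguchi acylation with acid 6 (through 19) comes back to the route at compound 30.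

Step 16 (semi-hydrogenation). The acrylate methylene or the newly formed vinyl oxirane may be reduced, and the Z,E-dienyl oxirane must then survive two more operations. The fallback closes the ring on the enyne and reduces afterwards with a dissolving-metal reagent that does not touch the methylene lactone. It sets out from compound 24: MnO2 gives the enynal F13, and the conditions of step 18 lead through the mesylate F14, the allylic bromide F15 and the hydroxy ester F16 to the cyclic enyne lactone F17. Zinc activated with Cu(OAc)2 and AgNO3 in MeOH/H2O reduces the conjugated ring alkyne to the cis-alkene, which comes back to the route at compound 30.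

Step 8 (carboalumination and hydroxymethylation with a free hydroxyl). The alanate may transfer its alkenyl group to formaldehyde poorly in the presence of the aluminium alkoxide. The fallback separates C–Al cleavage from C–C bond formation. It sets out from compound 12: the alkenylalane 13 is quenched with iodine to give the (2R,4E)-5-iodo-1-[(4-methoxybenzyl)oxy]-4-methylpent-4-en-2-ol F18, and Stille hydroxymethylation with Bu3SnCH2OH and Pd(PPh3)4 in dioxane at 80 °C comes back to the route at compound 15.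

## Further compounds

F1 | step 18 | 8-O-triethylsilyl ether of compound 18 | C#C[C@H]1O[C@]1(C)C[C@@H](O[Si](CC)(CC)CC)COCc1ccc(OC)cc1
F2 | step 18 | primary alcohol (C7–OH) from F1 | C#C[C@H]1O[C@]1(C)C[C@@H](O[Si](CC)(CC)CC)CO
F3 | step 18 | α-silyloxy aldehyde (C7 aldehyde) | C#C[C@H]1O[C@]1(C)C[C@@H](O[Si](CC)(CC)CC)C=O
F4 | step 18 | hydroxy acrylate adduct with 8-OTES (C7 epimers) | C#C[C@H]1O[C@]1(C)C[C@@H](O[Si](CC)(CC)CC)C(O)C(=C)C(=O)OC
F5 | step 18 | seco enyne diol with 8-OTES | OC/C=C(CO[Si](C)(C)C(C)(C)C)\C#C[C@H]1O[C@]1(C)C[C@@H](O[Si](CC)(CC)CC)C(O)C(=C)C(=O)OC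
F6 | step 18 | seco (2Z,4E)-diene diol with 8-OTES | OC/C=C(CO[Si](C)(C)C(C)(C)C)\C=C/[C@H]1O[C@]1(C)C[C@@H](O[Si](CC)(CC)CC)C(O)C(=C)C(=O)OC
F7 | step 18 | seco (2Z,4E)-dienal with 8-OTES | O=C/C=C(CO[Si](C)(C)C(C)(C)C)\C=C/[C@H]1O[C@]1(C)C[C@@H](O[Si](CC)(CC)CC)C(O)C(=C)C(=O)OC
F8 | step 18 | 7-O-mesylate of F7 | O=C/C=C(CO[Si](C)(C)C(C)(C)C)\C=C/[C@H]1O[C@]1(C)C[C@@H](O[Si](CC)(CC)CC)C(OS(C)(=O)=O)C(=C)C(=O)OC
F9 | step 18 | (Z)-2-(bromomethyl)enoate dienal with 8-OTES | O=C/C=C(CO[Si](C)(C)C(C)(C)C)\C=C/[C@H]1O[C@]1(C)C[C@@H](O[Si](CC)(CC)CC)/C=C(\CBr)C(=O)OC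
F10 | step 18 | ten-membered 6-hydroxy 12-methyl ester with 8-OTES | COC(=O)C(=C)[C@H]1[C@H](O)/C=C(CO[Si](C)(C)C(C)(C)C)\C=C/[C@H]2O[C@]2(C)C[C@H]1O[Si](CC)(CC)CC
F11 | step 18 | 8-O-TES 15-O-TBS lactone | C=C1C(=O)O[C@@H]2/C=C(CO[Si](C)(C)C(C)(C)C)\C=C/[C@H]3O[C@]3(C)C[C@@H](O[Si](CC)(CC)CC)[C@@H]12
F12 | step 18 | 8-hydroxy 15-O-TBS lactone | C=C1C(=O)O[C@@H]2/C=C(CO[Si](C)(C)C(C)(C)C)\C=C/[C@H]3O[C@]3(C)C[C@@H](O)[C@@H]12
F13 | step 16 | seco enynal (C6 aldehyde, C2≡C3, 7-OH) | O=C/C=C(CO[Si](C)(C)C(C)(C)C)\C#C[C@H]1O[C@]1(C)C[C@@H](OC(=O)/C(=C\C)CO[Si](C)(C)C(C)(C)C)C(O)C(=C)C(=O)OC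
F14 | step 16 | 7-O-mesylate of F13 | O=C/C=C(CO[Si](C)(C)C(C)(C)C)\C#C[C@H]1O[C@]1(C)C[C@@H](OC(=O)/C(=C\C)CO[Si](C)(C)C(C)(C)C)C(OS(C)(=O)=O)C(=C)C(=O)OC
F15 | step 16 | (Z)-2-(bromomethyl)enoate enynal | O=C/C=C(CO[Si](C)(C)C(C)(C)C)\C#C[C@H]1O[C@]1(C)C[C@@H](OC(=O)/C(=C\C)CO[Si](C)(C)C(C)(C)C)/C=C(\CBr)C(=O)OC
F16 | step 16 | ten-membered enyne 6-hydroxy 12-methyl ester | COC(=O)C(=C)[C@H]1[C@H](O)/C=C(CO[Si](C)(C)C(C)(C)C)\C#C[C@H]2O[C@]2(C)C[C@H]1OC(=O)/C(=C\C)CO[Si](C)(C)C(C)(C)C
F17 | step 16 | cyclic enyne lactone (2,3-didehydro analogue of 30) | C=C1C(=O)O[C@@H]2/C=C(CO[Si](C)(C)C(C)(C)C)\C#C[C@H]3O[C@]3(C)C[C@@H](OC(=O)/C(=C\C)CO[Si](C)(C)C(C)(C)C)[C@@H]12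
F18 | step 8 | (2R,4E)-5-iodo-1-[(4-methoxybenzyl)oxy]-4-methylpent-4-en-2-ol | I/C=C(\C)C[C@@H](O)COCc1ccc(OC)cc1
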